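**Assumption:** the target has no stereocentre, and its aryl–O and aryl–aryl bonds rotate freely. It is therefore achiral and needs no asymmetric step. Only the E-alkene geometry must be controlled; the transient sp3 centres are erased before the end.

## Retrosynthetic overview
1. Target 20 ⇒ tri-O-benzyl ether 19 by global debenzylation. All four benzene rings are bought, and the two pyranone rings are closed last, together, in one operation.
2. 19 ⇒ bis(β-keto dimethyl acetal) 17 by acid cyclisation ⇒ unsymmetrical bis-chalcone 15 by a double oxidative 1,2-aryl shift.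
3. 15 ⇒ two sequential intermolecular Claisen–Schmidt aldol condensations on a mono-masked diaryl-ether dialdehyde 5. The chloro ketone 8 reacts first, then ketone 13. Each new C–C bond becomes C2–C3 of one chromone.
4. 5 ⇒ SNAr of 4-fluorobenzaldehyde with acetal-phenol 3, which comes from 3,4-dihydroxybenzaldehyde.
5. 8 ⇒ C-acylation of 2-chlororesorcinol, which fixes Cl at the future C8. 13 ⇒ 2,4-dihydroxyacetophenone.

## Route

**Step 1**
Reactants: 1 3,4-dihydroxybenzaldehyde
Product: 2 4-(benzyloxy)-3-hydroxybenzaldehyde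
Conditions: BnBr (1.1 equiv), NaHCO3 (1.5 equiv), DMF, 40 °C, 20 h
Reagents that add atoms: benzyl bromide, BrCc1ccccc1
Why: Williamson etherification; the 4-OH is para to the formyl group and is the more acidic phenol, so the weak base ionises and benzylates it selectively and leaves the 3-OH free.

**Step 2**
Reactants: 2 4-(benzyloxy)-3-hydroxybenzaldehyde
Product: 3 2-(benzyloxy)-5-(1,3-dioxolan-2-yl)phenol
Conditions: HOCH2CH2OH (5 equiv), p-TsOH·H2O (2 mol%), toluene, Dean–Stark reflux; Et3N quench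
Reagents that add atoms: ethylene glycol, OCCO
Why: Acid-catalysed acetalisation with azeotropic water removal masks this aldehyde so that the two formyl groups of the later diaryl ether can be addressed one after the other.

**Step 3**
Reactants: 3 2-(benzyloxy)-5-(1,3-dioxolan-2-yl)phenol; 4 4-fluorobenzaldehyde
Product: 5 4-[2-(benzyloxy)-5-(1,3-dioxolan-2-yl)phenoxy]benzaldehyde
Conditions: K2CO3 (2 equiv), DMF, 120 °C, 12 h, N2
Reagents that add atoms: none
Why: SNAr (addition–elimination); the para-formyl group activates C–F towards the phenoxide of 3, and the basic medium leaves the dioxolane and benzyl ether untouched.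

**Step 4**
Reactants: 6 2-chlororesorcinol
Product: 7 1-(3-chloro-2,4-dihydroxyphenyl)ethan-1-one
Conditions: AcOH (1.5 equiv), BF3·OEt2 (4 equiv, neat), 90 °C, 3 h; then ice-water
Reagents that add atoms: acetic acid, CC(=O)O
Why: Friedel–Crafts (Nencki-type) C-acylation; C4 and C6 are equivalent and are the only positions ortho/para to both hydroxyls, so a single ketone forms with Cl locked between the two oxygens.

**Step 5**
Reactants: 7 1-(3-chloro-2,4-dihydroxyphenyl)ethan-1-one
Product: 8 1-[4-(benzyloxy)-3-chloro-2-hydroxyphenyl]ethan-1-one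
Conditions: BnBr (1.05 equiv), K2CO3 (1.2 equiv), acetone, reflux, 8 h
Reagents that add atoms: benzyl bromide, BrCc1ccccc1
Why: Williamson etherification; the 2-OH is hydrogen-bonded to the ketone and flanked by Cl, so only the 4-OH is alkylated.

**Step 6 (key step, first C–C bond)**
Reactants: 5 4-[2-(benzyloxy)-5-(1,3-dioxolan-2-yl)phenoxy]benzaldehyde; 8 1-[4-(benzyloxy)-3-chloro-2-hydroxyphenyl]ethan-1-one
Product: 10 (E)-1-[4-(benzyloxy)-3-chloro-2-hydroxyphenyl]-3-{4-[2-(benzyloxy)-5-(1,3-dioxolan-2-yl)phenoxy]phenyl}prop-2-en-1-one, via aldol adduct 9 (not isolated)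
Conditions: KOH (50% aq, 10 equiv), EtOH–THF 2:1, 0 °C → rt, 40 h; then ice/AcOH to pH 6
Reagents that add atoms: none
Why: Intermolecular Claisen–Schmidt aldol condensation; the enolate of 8 adds to the only free, non-enolisable aldehyde of 5, and E1cB loss of water erases the racemic carbinol centre and gives the thermodynamically preferred E-enone.

**Step 7**
Reactants: 10 the chalcone acetal from step 6
Product: 11 4-(benzyloxy)-3-(4-{(E)-3-[4-(benzyloxy)-3-chloro-2-hydroxyphenyl]-3-oxoprop-1-en-1-yl}phenoxy)benzaldehyde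
Conditions: 1 M aq HCl (cat.), THF, rt, 2 h
Reagents that add atoms: water, O
Why: Acetal hydrolysis; the para-benzyloxy group stabilises the oxocarbenium ion, so dilute acid at rt suffices, and under these conditions the enone, benzyl ethers and 2'-hydroxychalcone (no flavanone closure) persist.

**Step 8**
Reactants: 12 2,4-dihydroxyacetophenone
Product: 13 1-[4-(benzyloxy)-2-hydroxyphenyl]ethan-1-one
Conditions: BnBr (1.05 equiv), K2CO3 (1.2 equiv), acetone, reflux, 8 h
Reagents that add atoms: benzyl bromide, BrCc1ccccc1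
Why: Williamson etherification; the chelated 2-OH is far less nucleophilic than the 4-OH, so mono-benzylation is clean.

**Step 9 (key step, second C–C bond)**
Reactants: 11 the chalcone aldehyde from step 7; 13 1-[4-(benzyloxy)-2-hydroxyphenyl]ethan-1-one
Product: 15 (E)-1-[4-(benzyloxy)-2-hydroxyphenyl]-3-[4-(benzyloxy)-3-(4-{(E)-3-[4-(benzyloxy)-3-chloro-2-hydroxyphenyl]-3-oxoprop-1-en-1-yl}phenoxy)phenyl]prop-2-en-1-one, via aldol adduct 14 (not isolated)
Conditions: 13 (1.05 equiv), KOH (50% aq, 12 equiv), EtOH–THF 1:1, rt, 48 h; then cold 1 M HCl to pH 3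
Reagents that add atoms: none
Why: Second intermolecular Claisen–Schmidt aldol condensation; the enone already present sits as its electron-rich 2'-phenolate and is a poor Michael or retro-aldol substrate, so the enolate of 13 takes the aldehyde, and dehydration gives the E-enone.

**Step 10**
Reactants: 15 the bis-chalcone from step 9
Product: 16 the bis(2'-O-acetate) of bis-chalcone 15
Conditions: Ac2O (6 equiv), pyridine, DMAP (10 mol%), CH2Cl2, rt, 12 h
Reagents that add atoms: acetic anhydride, CC(=O)OC(C)=O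
Why: DMAP-catalysed O-acylation caps both chelated phenols, which shuts off the aurone/flavone cyclisations and phenol oxidation that compete with aryl migration in the next step.

**Step 11**
Reactants: 16 the bis-chalcone diacetate
Product: 17 the bis(3,3-dimethoxy-2-aryl-1-propanone) diacetate (mixture of diastereomers, used crude)
Conditions: Tl(NO3)3·3H2O (2.3 equiv), MeOH–CH2Cl2 3:1, rt, 5 h; filter TlNO3, NaHCO3 wash (thallium waste segregated)
Reagents that add atoms: methanol, CO
Why: Thallium(III)-mediated oxidative rearrangement of chalcones; methoxythallation and C–Tl heterolysis drive a 1,2-shift of each para-oxygenated aryl ring from Cβ to Cα, MeOH traps the oxocarbenium ion as the acetal, and the two new stereocentres form unselectively and are erased in step 12.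

**Step 12**
Reactants: 17 the bis-acetal diacetate
Product: 19 7-(benzyloxy)-3-[4-(benzyloxy)-3-{4-[7-(benzyloxy)-8-chloro-4-oxo-4H-chromen-3-yl]phenoxy}phenyl]-4H-chromen-4-one, via diphenol bis-acetal 18 (not isolated)
Conditions: 10% aq HCl, MeOH–THF 2:1, reflux, 6 h
Reagents that add atoms: none
Why: Acid methanolysis frees both phenols, which attack the activated acetal carbons and lose MeOH (cyclocondensation) to give both aromatic 4H-chromen-4-one rings, while aryl benzyl ethers and C–Cl are inert to dilute HCl.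

**Step 13**
Reactants: 19 tri-O-benzyl bisoflavolin K
Product: 20 bisoflavolin K, 8-chloro-7-hydroxy-3-{4-[2-hydroxy-5-(7-hydroxy-4-oxo-4H-chromen-3-yl)phenoxy]phenyl}-4H-chromen-4-one
Conditions: BCl3 (1 M in CH2Cl2, 9 equiv), C6HMe5 (12 equiv), CH2Cl2, −78 → 0 °C, 2 h; MeOH then H2O
Reagents that add atoms: none
Why: Lewis-acid debenzylation with a non-basic cation scavenger (the Friedel–Crafts trap prevents C-benzylation); unlike hydrogenolysis it touches neither the aryl chloride, the C2=C3 bonds nor the diaryl ether.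

## Compound list
1 | 3,4-dihydroxybenzaldehyde | O=Cc1ccc(O)c(O)c1 | starting material
2 | 4-(benzyloxy)-3-hydroxybenzaldehyde | O=Cc1ccc(OCc2ccccc2)c(O)c1 | intermediate
3 | 2-(benzyloxy)-5-(1,3-dioxolan-2-yl)phenol | Oc1cc(C2OCCO2)ccc1OCc1ccccc1 | intermediate
4 | 4-fluorobenzaldehyde | O=Cc1ccc(F)cc1 | starting material
5 | 4-[2-(benzyloxy)-5-(1,3-dioxolan-2-yl)phenoxy]benzaldehyde | O=Cc1ccc(Oc2cc(C3OCCO3)ccc2OCc2ccccc2)cc1 | intermediate
6 | 2-chlororesorcinol | Oc1cccc(O)c1Cl | starting material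
7 | 1-(3-chloro-2,4-dihydroxyphenyl)ethan-1-one | CC(=O)c1ccc(O)c(Cl)c1O | intermediate
8 | 1-[4-(benzyloxy)-3-chloro-2-hydroxyphenyl]ethan-1-one | CC(=O)c1ccc(OCc2ccccc2)c(Cl)c1O | intermediate
9 | first aldol adduct, β-hydroxy ketone (racemic, not isolated) | O=C(CC(O)c1ccc(Oc2cc(C3OCCO3)ccc2OCc2ccccc2)cc1)c1ccc(OCc2ccccc2)c(Cl)c1O | intermediate
10 | (E)-chalcone acetal | O=C(/C=C/c1ccc(Oc2cc(C3OCCO3)ccc2OCc2ccccc2)cc1)c1ccc(OCc2ccccc2)c(Cl)c1O | intermediate
11 | (E)-chalcone aldehyde | O=Cc1ccc(OCc2ccccc2)c(Oc2ccc(/C=C/C(=O)c3ccc(OCc4ccccc4)c(Cl)c3O)cc2)c1 | intermediate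
12 | 2,4-dihydroxyacetophenone | CC(=O)c1ccc(O)cc1O | starting material
13 | 1-[4-(benzyloxy)-2-hydroxyphenyl]ethan-1-one | CC(=O)c1ccc(OCc2ccccc2)cc1O | intermediate
14 | second aldol adduct, β-hydroxy ketone (racemic, not isolated) | O=C(CC(O)c1ccc(OCc2ccccc2)c(Oc2ccc(/C=C/C(=O)c3ccc(OCc4ccccc4)c(Cl)c3O)cc2)c1)c1ccc(OCc2ccccc2)cc1O | intermediate
15 | (E,E)-bis-chalcone | O=C(/C=C/c1ccc(OCc2ccccc2)c(Oc2ccc(/C=C/C(=O)c3ccc(OCc4ccccc4)c(Cl)c3O)cc2)c1)c1ccc(OCc2ccccc2)cc1O | intermediate
16 | (E,E)-bis-chalcone diacetate | CC(=O)Oc1cc(OCc2ccccc2)ccc1C(=O)/C=C/c1ccc(OCc2ccccc2)c(Oc2ccc(/C=C/C(=O)c3ccc(OCc4ccccc4)c(Cl)c3OC(C)=O)cc2)c1 | intermediate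
17 | bis(β-keto dimethyl acetal) diacetate (diastereomer mixture, racemic) | CC(=O)Oc1cc(OCc2ccccc2)ccc1C(=O)C(C(OC)OC)c1ccc(OCc2ccccc2)c(Oc2ccc(C(C(OC)OC)C(=O)c3ccc(OCc4ccccc4)c(Cl)c3OC(C)=O)cc2)c1 | intermediate
18 | diphenol bis(β-keto dimethyl acetal) (diastereomer mixture, not isolated) | COC(OC)C(C(=O)c1ccc(OCc2ccccc2)cc1O)c1ccc(OCc2ccccc2)c(Oc2ccc(C(C(OC)OC)C(=O)c3ccc(OCc4ccccc4)c(Cl)c3O)cc2)c1 | intermediate
19 | tri-O-benzyl bisoflavolin K | O=c1c(-c2ccc(OCc3ccccc3)c(Oc3ccc(-c4coc5c(Cl)c(OCc6ccccc6)ccc5c4=O)cc3)c2)coc2cc(OCc3ccccc3)ccc12 | intermediate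
20 | bisoflavolin K | O=c1c(-c2ccc(O)c(Oc3ccc(-c4coc5c(Cl)c(O)ccc5c4=O)cc3)c2)coc2cc(O)ccc12 | target

## Summary
Total step count: 13.
Longest linear sequence: 10 steps (1, 2, 3, 6, 7, 9, 10, 11, 12, 13).

## Steps most likely to fail, with fallbacks

**Step 11 (double Tl(III) aryl shift).** Both enones must rearrange cleanly in one poorly soluble molecule. The 4-aryloxyphenyl ring also migrates less readily than a 4-alkoxyphenyl ring.

The fallback sets out from 15 and returns at 19. It reaches the same skeleton by an epoxide/1,2-aroyl shift instead of an oxidative aryl shift.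
- 15 is capped with MOMCl/iPr2NEt in CH2Cl2 to give the bis-chalcone bis(methoxymethyl) ether F1.
- Weitz–Scheffer epoxidation (30% H2O2, NaOH, MeOH–THF, 0 °C) gives the bis(trans-α,β-epoxy ketone) F2.
- BF3·OEt2 in CH2Cl2 at 0 °C opens each epoxide at the benzylic carbon. The aroyl group migrates, giving the bis(α-formyl deoxybenzoin) bis-MOM ether F3.
- Warming with HCl in MeOH removes the MOM groups to give the diphenol bis(α-formyl deoxybenzoin) F4, which cyclodehydrates in the same pot to 19.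

**Step 9 (second aldol on an enone-bearing, electron-rich aldehyde).** The risks are Michael addition to the first enone, hydroxide-induced retro-aldol scrambling, and slow conversion.

The fallback sets out from 13 and returns at 15. It replaces the equilibrating condensation with an irreversible, base-free Wittig olefination.
- 13 is α-brominated with CuBr2 in refluxing EtOAc–CHCl3 to give 1-[4-(benzyloxy)-2-hydroxyphenyl]-2-bromoethan-1-one F5.
- PPh3 in toluene at rt gives the phenacyl triphenylphosphonium bromide F6.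
- Aqueous Na2CO3/CH2Cl2 gives the stabilised aroylmethylene triphenylphosphorane F7.
- F7 is heated with aldehyde 11 in toluene at 100 °C and gives 15 as the E-alkene.

**Step 2 (acetal of an electron-rich, phenol-bearing aldehyde).** The equilibrium is unfavourable, and the product is labile on silica and in storage.

The fallback sets out from 2 and returns at 11. It masks the aldehyde by oxidation level instead of as an acetal.
- NaBH4 in MeOH reduces 2 to 2-(benzyloxy)-5-(hydroxymethyl)phenol F8.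
- The phenoxide of F8 reacts chemoselectively with 4 (K2CO3, DMF, 110 °C) to give 4-[2-(benzyloxy)-5-(hydroxymethyl)phenoxy]benzaldehyde F9.
- Claisen–Schmidt condensation of F9 with 8 (KOH, EtOH–THF) passes through the β-hydroxy ketone adduct F10 and gives the (E)-chalcone benzylic alcohol F11.
- Activated MnO2 in CH2Cl2 oxidises only the benzylic alcohol and delivers 11.

## Further compounds
F1 | step 11 | bis-chalcone bis(methoxymethyl) ether | COCOc1cc(OCc2ccccc2)ccc1C(=O)/C=C/c1ccc(OCc2ccccc2)c(Oc2ccc(/C=C/C(=O)c3ccc(OCc4ccccc4)c(Cl)c3OCOC)cc2)c1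
F2 | step 11 | bis(trans-α,β-epoxy ketone), racemic diastereomer mixture | COCOc1cc(OCc2ccccc2)ccc1C(=O)C1OC1c1ccc(OCc2ccccc2)c(Oc2ccc(C3OC3C(=O)c3ccc(OCc4ccccc4)c(Cl)c3OCOC)cc2)c1
F3 | step 11 | bis(α-formyl deoxybenzoin) bis-MOM ether, diastereomer mixture | COCOc1cc(OCc2ccccc2)ccc1C(=O)C(C=O)c1ccc(OCc2ccccc2)c(Oc2ccc(C(C=O)C(=O)c3ccc(OCc4ccccc4)c(Cl)c3OCOC)cc2)c1
F4 | step 11 | diphenol bis(α-formyl deoxybenzoin), diastereomer mixture | O=CC(C(=O)c1ccc(OCc2ccccc2)cc1O)c1ccc(OCc2ccccc2)c(Oc2ccc(C(C=O)C(=O)c3ccc(OCc4ccccc4)c(Cl)c3O)cc2)c1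
F5 | step 9 | 1-[4-(benzyloxy)-2-hydroxyphenyl]-2-bromoethan-1-one | O=C(CBr)c1ccc(OCc2ccccc2)cc1O
F6 | step 9 | {2-[4-(benzyloxy)-2-hydroxyphenyl]-2-oxoethyl}triphenylphosphonium bromide | O=C(C[P+](c1ccccc1)(c1ccccc1)c1ccccc1)c1ccc(OCc2ccccc2)cc1O.[Br-]
F7 | step 9 | 1-[4-(benzyloxy)-2-hydroxyphenyl]-2-(triphenyl-λ5-phosphanylidene)ethan-1-one | O=C(C=P(c1ccccc1)(c1ccccc1)c1ccccc1)c1ccc(OCc2ccccc2)cc1O
F8 | step 2 | 2-(benzyloxy)-5-(hydroxymethyl)phenol | OCc1ccc(OCc2ccccc2)c(O)c1
F9 | step 2 | 4-[2-(benzyloxy)-5-(hydroxymethyl)phenoxy]benzaldehyde | O=Cc1ccc(Oc2cc(CO)ccc2OCc2ccccc2)cc1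
F10 | step 2 | β-hydroxy ketone adduct of F9 and 8 (racemic) | O=C(CC(O)c1ccc(Oc2cc(CO)ccc2OCc2ccccc2)cc1)c1ccc(OCc2ccccc2)c(Cl)c1O
F11 | step 2 | (E)-chalcone benzylic alcohol | O=C(/C=C/c1ccc(Oc2cc(CO)ccc2OCc2ccccc2)cc1)c1ccc(OCc2ccccc2)c(Cl)c1O
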